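## Retrosynthetic overview

1. The target, (3S,4R,3′R,6′R)-β,ε-carotene-3,4,3′-triol, is cut at C11=C12 (Wittig) into an ε-C25 phosphonium salt and a β-C15 aldehyde; the C25 unit is cut at C11′=C12′ into an ε-C15 phosphonium salt and the C10 dialdehyde.
2. Each C15 unit comes from a C10 ring aldehyde and a C5 phosphonate (Horner–Wadsworth–Emmons).
3. Both ring aldehydes come from one racemic trans-4-hydroxycyclohexene ester that a lipase splits: the (1R,4R) half becomes the ε ring, the (1S,4S) half becomes the β ring (OH-directed epoxidation, then E1cB opening gives the cis-diol and the C5=C6 bond).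
4. The only ring-forming event comes first: intramolecular aldol condensation of the 1,5-diketone from ethyl acetoacetate and mesityl oxide; both end rings of the carotenoid descend from this one cyclohexenone.

Abbreviation: TBSO = (tert-butyldimethylsilyl)oxy.

Assumption: the lipase acetylates the (4S)-alcohol of 7 (usual lipase preference, ring CH2–CMe2 side as the large group); if it took the (4R)-alcohol instead, free alcohol and acetate would simply change branches.

## Route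

**Step 1**
Reactants: 1 ethyl acetoacetate; 2 mesityl oxide
Product: 4 ethyl 2,6,6-trimethyl-4-oxocyclohex-2-ene-1-carboxylate (racemic), via Michael adduct 3 (not isolated)
Conditions: ZnCl2 (20 mol %), heptane–toluene, reflux, Dean–Stark, 48 h
Reagents that add atoms: none
Why: ZnCl2-promoted Michael addition of the acetoacetate enol to mesityl oxide gives 1,5-diketone 3, whose methyl-ketone enol closes the six-membered ring onto the acetoacetate carbonyl by intramolecular aldol condensation (Robinson-type annulation), water removal pulling it to the conjugated enone; the one stereocentre (C1) forms racemic and is still labile.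

**Step 2**
Reactants: 4 keto ester
Product: 5 ethyl (1R*,4S*)-4-hydroxy-2,6,6-trimethylcyclohex-2-ene-1-carboxylate (racemic; OH cis to ester)
Conditions: L-Selectride (1.2 equiv), THF, −78 °C; H2O
Reagents that add atoms: none
Why: Steric-approach-controlled 1,2-reduction: the bulky trialkylborohydride cannot add 1,4 to the β,β-disubstituted enone and attacks the carbonyl from the face away from the C1 ester, so the new C4–OH is cis to the ester (relative configuration only).

**Step 3**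
Reactants: 5 cis-hydroxy ester
Product: 6 ethyl (1R*,4R*)-2,6,6-trimethyl-4-[(4-nitrobenzoyl)oxy]cyclohex-2-ene-1-carboxylate (racemic; trans)
Conditions: 4-nitrobenzoic acid, PPh3, DIAD, THF, 0 °C → rt
Reagents that add atoms: 4-nitrobenzoic acid, OC(=O)c1ccc(cc1)[N+](=O)[O-]
Why: Mitsunobu reaction: SN2 displacement of the oxyphosphonium by 4-nitrobenzoate inverts C4 and gives the 1,4-trans relationship needed for the ε ring, while C1 is untouched.

**Step 4**
Reactants: 6 trans 4-nitrobenzoate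
Product: 7 ethyl (1R*,4R*)-4-hydroxy-2,6,6-trimethylcyclohex-2-ene-1-carboxylate (racemic; trans)
Conditions: K2CO3 (cat.), EtOH, rt
Reagents that add atoms: none
Why: Base-catalysed transesterification in ethanol cleaves only the activated aryl ester and leaves the ethyl ester and both stereocentres as they are.

**Step 5**
Reactants: 7 racemic trans-hydroxy ester
Product: 8 ethyl (1R,4R)-4-hydroxy-2,6,6-trimethylcyclohex-2-ene-1-carboxylate (unreacted alcohol) and 9 ethyl (1S,4S)-4-acetoxy-2,6,6-trimethylcyclohex-2-ene-1-carboxylate (acetate)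
Conditions: lipase PS (Burkholderia cepacia, immobilised), vinyl acetate, MTBE, 30 °C, to 50 % conversion; chromatography
Reagents that add atoms: vinyl acetate, C=COC(C)=O
Why: Lipase-catalysed kinetic resolution by irreversible acyl transfer: the enzyme acetylates the (4S)-alcohol and leaves the (1R,4R)-alcohol, which fixes the absolute configuration of both end rings at once because 8 feeds the ε ring and 9 the β ring.

**Step 6**
Reactants: 8 (1R,4R)-hydroxy ester
Product: 10 ethyl (1R,4R)-4-TBSO-2,6,6-trimethylcyclohex-2-ene-1-carboxylate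
Conditions: TBSCl, imidazole, DMF, rt
Reagents that add atoms: tert-butyldimethylsilyl chloride, CC(C)(C)[Si](C)(C)Cl
Why: Silyl ether formation masks the allylic OH against the hydride, oxidation and Appel steps ahead without touching a stereocentre.

**Step 7**
Reactants: 10 silyl ether ester
Product: 11 [(1R,4R)-4-TBSO-2,6,6-trimethylcyclohex-2-en-1-yl]methanol
Conditions: DIBAL-H (2.5 equiv), CH2Cl2, −78 → 0 °C; Rochelle salt
Reagents that add atoms: none
Why: DIBAL-H reduction of the ester to the primary alcohol; the Lewis-acidic hydride does not enolise C1.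

**Step 8**
Reactants: 11 primary alcohol
Product: 12 (1R,4R)-4-TBSO-2,6,6-trimethylcyclohex-2-ene-1-carbaldehyde
Conditions: Dess–Martin periodinane, NaHCO3, CH2Cl2, 0 °C; used crude at once
Reagents that add atoms: none
Why: Dess–Martin oxidation under buffered, non-basic conditions gives the α-branched β,γ-unsaturated aldehyde without epimerising C1 or moving the double bond.

**Step 9**
Reactants: 12 ring aldehyde; 13 triethyl 3-methyl-4-phosphonocrotonate
Product: 14 ethyl (2E,4E)-5-[(1R,4R)-4-TBSO-2,6,6-trimethylcyclohex-2-en-1-yl]-3-methylpenta-2,4-dienoate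
Conditions: 13 (1.4 equiv), LiHMDS (1.3 equiv), THF–DMPU, −78 °C; then 12, −78 → 0 °C
Reagents that add atoms: none
Why: Vinylogous Horner–Wadsworth–Emmons olefination: the lithium phosphonate adds to the aldehyde at −78 °C faster than it deprotonates the hindered α-CH, the new C7=C8 bond is E and the 2E geometry comes from the equilibrating phosphonate anion (minor 2Z isomer and any C1 epimer, a diastereomer, are removed by chromatography).

**Step 10**
Reactants: 14 ε-C15 ester
Product: 15 (2E,4E)-5-[(1R,4R)-4-TBSO-2,6,6-trimethylcyclohex-2-en-1-yl]-3-methylpenta-2,4-dien-1-ol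
Conditions: DIBAL-H (2.2 equiv), CH2Cl2, −78 °C
Reagents that add atoms: none
Why: DIBAL-H 1,2-reduction of the dienoate to the allylic alcohol.

**Step 11**
Reactants: 15 ε-C15 alcohol
Product: 17 [(2E,4E)-5-[(1R,4R)-4-TBSO-2,6,6-trimethylcyclohex-2-en-1-yl]-3-methylpenta-2,4-dien-1-yl]triphenylphosphonium bromide, via C15 allylic bromide 16 (not isolated)
Conditions: CBr4, PPh3 (1.1 equiv each), CH2Cl2, −20 °C; then PPh3 (1.2 equiv), rt
Reagents that add atoms: carbon tetrabromide, BrC(Br)(Br)Br; triphenylphosphine, c1ccc(cc1)P(c1ccccc1)c1ccccc1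
Why: Appel bromination under neutral conditions followed by SN2 quaternisation of PPh3 by the primary allylic bromide, so no acid reaches the allylic silyl ether.

**Step 12**
Reactants: 17 ε-C15 phosphonium bromide; 18 (2E,4E,6E)-2,7-dimethylocta-2,4,6-trienedial
Product: 19 (2E,4E,6E,8E,10E,12E)-13-[(1R,4R)-4-TBSO-2,6,6-trimethylcyclohex-2-en-1-yl]-2,7,11-trimethyltrideca-2,4,6,8,10,12-hexaenal
Conditions: 18 (2 equiv), NaOMe, CH2Cl2–MeOH, 0 °C → rt; then heptane, 80 °C (Z → E)
Reagents that add atoms: none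
Why: Wittig olefination with the dialdehyde in excess gives the mono-adduct; the C11′=C12′ Z isomer formed alongside isomerises thermally to all-E and the doubly allylic C6′–H is not touched.

**Step 13**
Reactants: 19 ε-C25 aldehyde
Product: 20 (2E,4E,6E,8E,10E,12E)-13-[(1R,4R)-4-TBSO-2,6,6-trimethylcyclohex-2-en-1-yl]-2,7,11-trimethyltrideca-2,4,6,8,10,12-hexaen-1-ol
Conditions: NaBH4, THF–MeOH, 0 °C
Reagents that add atoms: none
Why: Borohydride 1,2-reduction touches only the aldehyde of the polyenal.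

**Step 14**
Reactants: 20 ε-C25 alcohol
Product: 22 [(2E,4E,6E,8E,10E,12E)-13-[(1R,4R)-4-TBSO-2,6,6-trimethylcyclohex-2-en-1-yl]-2,7,11-trimethyltrideca-2,4,6,8,10,12-hexaen-1-yl]triphenylphosphonium bromide, via C25 allylic bromide 21 (not isolated)
Conditions: CBr4, PPh3 (1.1 equiv each), CH2Cl2, −30 °C, dark; then PPh3 (1.2 equiv), rt
Reagents that add atoms: carbon tetrabromide, BrC(Br)(Br)Br; triphenylphosphine, c1ccc(cc1)P(c1ccccc1)c1ccccc1
Why: Appel bromination then SN2 quaternisation as in step 11, kept cold and dark because the polyenyl bromide is labile.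

**Step 15**
Reactants: 9 (1S,4S)-acetate
Product: 23 ethyl (1S,4S)-4-hydroxy-2,6,6-trimethylcyclohex-2-ene-1-carboxylate
Conditions: K2CO3 (cat.), EtOH, rt
Reagents that add atoms: none
Why: Base-catalysed ethanolysis removes the acetate and frees the OH that must direct the next step; the ethyl ester is unchanged in ethanol.

**Step 16**
Reactants: 23 (1S,4S)-hydroxy ester
Product: 24 ethyl (1R,2S,5S,6S)-5-hydroxy-1,3,3-trimethyl-7-oxabicyclo[4.1.0]heptane-2-carboxylate (oxirane cis to OH, trans to ester)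
Conditions: mCPBA, CH2Cl2, 0 °C
Reagents that add atoms: mCPBA, OOC(=O)c1cccc(Cl)c1
Why: Hydroxyl-directed (Henbest) peracid epoxidation: hydrogen bonding to the allylic OH delivers oxygen to its face, which is also the face away from the ester, so the new C–O bonds are cis to the OH.

**Step 17**
Reactants: 24 epoxy alcohol
Product: 25 ethyl (3R,4S)-3,4-dihydroxy-2,6,6-trimethylcyclohex-1-ene-1-carboxylate (cis-diol; carotenoid numbering 3S,4R)
Conditions: NaOEt (0.3 equiv), EtOH, 0 °C → rt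
Reagents that add atoms: none
Why: E1cB opening of the β,γ-epoxy ester: the ester enolate expels the oxirane C–O bond at the neighbouring carbon and gives the conjugated tetrasubstituted enoate, and because the other oxirane C–O bond is not broken the new OH stays cis to the old one while the former ester-bearing stereocentre disappears.

**Step 18**
Reactants: 25 cis-diol ester
Product: 26 ethyl (3R,4S)-3,4-bis(TBSO)-2,6,6-trimethylcyclohex-1-ene-1-carboxylate
Conditions: TBSOTf (2.5 equiv), 2,6-lutidine, CH2Cl2, 0 °C → rt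
Reagents that add atoms: tert-butyldimethylsilyl triflate, CC(C)(C)[Si](C)(C)OS(=O)(=O)C(F)(F)F
Why: Silylation with the silyl triflate protects both hindered secondary hydroxyls for the hydride, base and ylide steps ahead, with fluoride-labile groups that come off without acid.

**Step 19**
Reactants: 26 bis-silyl ether ester
Product: 27 [(3R,4S)-3,4-bis(TBSO)-2,6,6-trimethylcyclohex-1-en-1-yl]methanol
Conditions: DIBAL-H (3 equiv), CH2Cl2, −78 → 0 °C
Reagents that add atoms: none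
Why: DIBAL-H 1,2-reduction of the hindered conjugated ester to the allylic alcohol.

**Step 20**
Reactants: 27 allylic alcohol
Product: 28 (3R,4S)-3,4-bis(TBSO)-2,6,6-trimethylcyclohex-1-ene-1-carbaldehyde
Conditions: MnO2 (activated, excess), CH2Cl2, rt
Reagents that add atoms: none
Why: MnO2 oxidises the allylic alcohol to the enal under neutral conditions.

**Step 21**
Reactants: 28 ring enal; 13 triethyl 3-methyl-4-phosphonocrotonate
Product: 29 ethyl (2E,4E)-5-[(3R,4S)-3,4-bis(TBSO)-2,6,6-trimethylcyclohex-1-en-1-yl]-3-methylpenta-2,4-dienoate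
Conditions: 13 (1.5 equiv), LiHMDS (1.4 equiv), THF–DMPU, −78 °C; then 28, −78 °C → rt
Reagents that add atoms: none
Why: Vinylogous Horner–Wadsworth–Emmons olefination of the hindered enal with the weakly basic lithium phosphonate gives the E,E-dienoate, the new C7=C8 bond being E.

**Step 22**
Reactants: 29 β-C15 ester
Product: 30 (2E,4E)-5-[(3R,4S)-3,4-bis(TBSO)-2,6,6-trimethylcyclohex-1-en-1-yl]-3-methylpenta-2,4-dien-1-ol
Conditions: DIBAL-H (2.2 equiv), CH2Cl2, −78 °C
Reagents that add atoms: none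
Why: DIBAL-H 1,2-reduction of the dienoate to the allylic alcohol.

**Step 23**
Reactants: 30 β-C15 alcohol
Product: 31 (2E,4E)-5-[(3R,4S)-3,4-bis(TBSO)-2,6,6-trimethylcyclohex-1-en-1-yl]-3-methylpenta-2,4-dienal
Conditions: MnO2, CH2Cl2, rt
Reagents that add atoms: none
Why: MnO2 allylic oxidation gives the trienal without touching the silyl ethers or the alkene geometry.

**Step 24**
Reactants: 22 ε-C25 phosphonium bromide; 31 β-C15 aldehyde
Product: 32 (3S,4R,3′R,6′R)-3,4,3′-tris(TBSO)-β,ε-carotene (all-E)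
Conditions: NaOMe, CH2Cl2–MeOH, 0 °C → rt; then heptane, 90 °C, dark (11Z → all-E)
Reagents that add atoms: none
Why: Wittig olefination of the C25 ylide with the C15 aldehyde forms C11=C12; the 11Z isomer isomerises thermally, and putting the 4-silyloxy ring on the aldehyde partner keeps that leaving group out of conjugation with a carbanion.

**Step 25**
Reactants: 32 tris-silyl ether
Product: 33 (3S,4R,3′R,6′R)-β,ε-carotene-3,4,3′-triol (target)
Conditions: TBAF, AcOH (1:1, 6 equiv), THF, rt → 40 °C, dark, Ar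
Reagents that add atoms: none
Why: Fluoride-induced desilylation buffered with acetic acid frees the three hydroxyls without strong acid or base, so the allylic alcohols, the doubly allylic C6′–H and the polyene survive.

## Compound list

1 | ethyl acetoacetate | CCOC(=O)CC(C)=O | starting material
2 | mesityl oxide (4-methylpent-3-en-2-one) | CC(=O)C=C(C)C | starting material
3 | ethyl 2-acetyl-3,3-dimethyl-5-oxohexanoate (racemic) | CCOC(=O)C(C(C)=O)C(C)(C)CC(C)=O | intermediate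
4 | ethyl 2,6,6-trimethyl-4-oxocyclohex-2-ene-1-carboxylate (racemic) | CCOC(=O)C1C(C)=CC(=O)CC1(C)C | intermediate
5 | ethyl (1R*,4S*)-4-hydroxy-2,6,6-trimethylcyclohex-2-ene-1-carboxylate (racemate, both enantiomers written) | CC1=C[C@@H](O)CC(C)(C)[C@H]1C(=O)OCC.CC1=C[C@H](O)CC(C)(C)[C@@H]1C(=O)OCC | intermediate
6 | ethyl (1R*,4R*)-2,6,6-trimethyl-4-[(4-nitrobenzoyl)oxy]cyclohex-2-ene-1-carboxylate (racemate, both enantiomers written) | CC1=C[C@H](OC(=O)c2ccc(cc2)[N+](=O)[O-])CC(C)(C)[C@H]1C(=O)OCC.CC1=C[C@@H](OC(=O)c2ccc(cc2)[N+](=O)[O-])CC(C)(C)[C@@H]1C(=O)OCC | intermediate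
7 | ethyl (1R*,4R*)-4-hydroxy-2,6,6-trimethylcyclohex-2-ene-1-carboxylate (racemate, both enantiomers written) | CC1=C[C@H](O)CC(C)(C)[C@H]1C(=O)OCC.CC1=C[C@@H](O)CC(C)(C)[C@@H]1C(=O)OCC | intermediate
8 | ethyl (1R,4R)-4-hydroxy-2,6,6-trimethylcyclohex-2-ene-1-carboxylate | CC1=C[C@H](O)CC(C)(C)[C@H]1C(=O)OCC | intermediate
9 | ethyl (1S,4S)-4-acetoxy-2,6,6-trimethylcyclohex-2-ene-1-carboxylate | CC1=C[C@@H](OC(C)=O)CC(C)(C)[C@@H]1C(=O)OCC | intermediate
10 | ethyl (1R,4R)-4-TBSO-2,6,6-trimethylcyclohex-2-ene-1-carboxylate | CC1=C[C@H](O[Si](C)(C)C(C)(C)C)CC(C)(C)[C@H]1C(=O)OCC | intermediate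
11 | [(1R,4R)-4-TBSO-2,6,6-trimethylcyclohex-2-en-1-yl]methanol | CC1=C[C@H](O[Si](C)(C)C(C)(C)C)CC(C)(C)[C@H]1CO | intermediate
12 | (1R,4R)-4-TBSO-2,6,6-trimethylcyclohex-2-ene-1-carbaldehyde | CC1=C[C@H](O[Si](C)(C)C(C)(C)C)CC(C)(C)[C@H]1C=O | intermediate
13 | triethyl 3-methyl-4-phosphonocrotonate, ethyl (2E)-4-(diethoxyphosphoryl)-3-methylbut-2-enoate (sold as E/Z mixture) | CCOC(=O)/C=C(\C)CP(=O)(OCC)OCC | starting material
14 | ethyl (2E,4E)-5-[(1R,4R)-4-TBSO-2,6,6-trimethylcyclohex-2-en-1-yl]-3-methylpenta-2,4-dienoate | CC1=C[C@H](O[Si](C)(C)C(C)(C)C)CC(C)(C)[C@H]1/C=C/C(C)=C/C(=O)OCC | intermediate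
15 | (2E,4E)-5-[(1R,4R)-4-TBSO-2,6,6-trimethylcyclohex-2-en-1-yl]-3-methylpenta-2,4-dien-1-ol | CC1=C[C@H](O[Si](C)(C)C(C)(C)C)CC(C)(C)[C@H]1/C=C/C(C)=C/CO | intermediate
16 | (2E,4E)-1-bromo-5-[(1R,4R)-4-TBSO-2,6,6-trimethylcyclohex-2-en-1-yl]-3-methylpenta-2,4-diene | CC1=C[C@H](O[Si](C)(C)C(C)(C)C)CC(C)(C)[C@H]1/C=C/C(C)=C/CBr | intermediate
17 | [(2E,4E)-5-[(1R,4R)-4-TBSO-2,6,6-trimethylcyclohex-2-en-1-yl]-3-methylpenta-2,4-dien-1-yl]triphenylphosphonium bromide | CC1=C[C@H](O[Si](C)(C)C(C)(C)C)CC(C)(C)[C@H]1/C=C/C(C)=C/C[P+](c1ccccc1)(c1ccccc1)c1ccccc1.[Br-] | intermediate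
18 | (2E,4E,6E)-2,7-dimethylocta-2,4,6-trienedial (C10 dialdehyde) | O=C/C(C)=C/C=C/C=C(C)/C=O | starting material
19 | (2E,4E,6E,8E,10E,12E)-13-[(1R,4R)-4-TBSO-2,6,6-trimethylcyclohex-2-en-1-yl]-2,7,11-trimethyltrideca-2,4,6,8,10,12-hexaenal | CC1=C[C@H](O[Si](C)(C)C(C)(C)C)CC(C)(C)[C@H]1/C=C/C(C)=C/C=C/C(C)=C/C=C/C=C(C)/C=O | intermediate
20 | (2E,4E,6E,8E,10E,12E)-13-[(1R,4R)-4-TBSO-2,6,6-trimethylcyclohex-2-en-1-yl]-2,7,11-trimethyltrideca-2,4,6,8,10,12-hexaen-1-ol | CC1=C[C@H](O[Si](C)(C)C(C)(C)C)CC(C)(C)[C@H]1/C=C/C(C)=C/C=C/C(C)=C/C=C/C=C(C)/CO | intermediate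
21 | (2E,4E,6E,8E,10E,12E)-1-bromo-13-[(1R,4R)-4-TBSO-2,6,6-trimethylcyclohex-2-en-1-yl]-2,7,11-trimethyltrideca-2,4,6,8,10,12-hexaene | CC1=C[C@H](O[Si](C)(C)C(C)(C)C)CC(C)(C)[C@H]1/C=C/C(C)=C/C=C/C(C)=C/C=C/C=C(C)/CBr | intermediate
22 | [(2E,4E,6E,8E,10E,12E)-13-[(1R,4R)-4-TBSO-2,6,6-trimethylcyclohex-2-en-1-yl]-2,7,11-trimethyltrideca-2,4,6,8,10,12-hexaen-1-yl]triphenylphosphonium bromide | CC1=C[C@H](O[Si](C)(C)C(C)(C)C)CC(C)(C)[C@H]1/C=C/C(C)=C/C=C/C(C)=C/C=C/C=C(C)/C[P+](c1ccccc1)(c1ccccc1)c1ccccc1.[Br-] | intermediate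
23 | ethyl (1S,4S)-4-hydroxy-2,6,6-trimethylcyclohex-2-ene-1-carboxylate | CC1=C[C@@H](O)CC(C)(C)[C@@H]1C(=O)OCC | intermediate
24 | ethyl (1R,2S,5S,6S)-5-hydroxy-1,3,3-trimethyl-7-oxabicyclo[4.1.0]heptane-2-carboxylate | C[C@]12O[C@H]1[C@@H](O)CC(C)(C)[C@@H]2C(=O)OCC | intermediate
25 | ethyl (3R,4S)-3,4-dihydroxy-2,6,6-trimethylcyclohex-1-ene-1-carboxylate | CCOC(=O)C1=C(C)[C@@H](O)[C@@H](O)CC1(C)C | intermediate
26 | ethyl (3R,4S)-3,4-bis(TBSO)-2,6,6-trimethylcyclohex-1-ene-1-carboxylate | CCOC(=O)C1=C(C)[C@@H](O[Si](C)(C)C(C)(C)C)[C@@H](O[Si](C)(C)C(C)(C)C)CC1(C)C | intermediate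
27 | [(3R,4S)-3,4-bis(TBSO)-2,6,6-trimethylcyclohex-1-en-1-yl]methanol | OCC1=C(C)[C@@H](O[Si](C)(C)C(C)(C)C)[C@@H](O[Si](C)(C)C(C)(C)C)CC1(C)C | intermediate
28 | (3R,4S)-3,4-bis(TBSO)-2,6,6-trimethylcyclohex-1-ene-1-carbaldehyde | O=CC1=C(C)[C@@H](O[Si](C)(C)C(C)(C)C)[C@@H](O[Si](C)(C)C(C)(C)C)CC1(C)C | intermediate
29 | ethyl (2E,4E)-5-[(3R,4S)-3,4-bis(TBSO)-2,6,6-trimethylcyclohex-1-en-1-yl]-3-methylpenta-2,4-dienoate | CCOC(=O)/C=C(C)/C=C/C1=C(C)[C@@H](O[Si](C)(C)C(C)(C)C)[C@@H](O[Si](C)(C)C(C)(C)C)CC1(C)C | intermediate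
30 | (2E,4E)-5-[(3R,4S)-3,4-bis(TBSO)-2,6,6-trimethylcyclohex-1-en-1-yl]-3-methylpenta-2,4-dien-1-ol | OC/C=C(C)/C=C/C1=C(C)[C@@H](O[Si](C)(C)C(C)(C)C)[C@@H](O[Si](C)(C)C(C)(C)C)CC1(C)C | intermediate
31 | (2E,4E)-5-[(3R,4S)-3,4-bis(TBSO)-2,6,6-trimethylcyclohex-1-en-1-yl]-3-methylpenta-2,4-dienal | O=C/C=C(C)/C=C/C1=C(C)[C@@H](O[Si](C)(C)C(C)(C)C)[C@@H](O[Si](C)(C)C(C)(C)C)CC1(C)C | intermediate
32 | (3S,4R,3′R,6′R)-3,4,3′-tris(TBSO)-β,ε-carotene (all-E) | CC1=C[C@H](O[Si](C)(C)C(C)(C)C)CC(C)(C)[C@H]1/C=C/C(C)=C/C=C/C(C)=C/C=C/C=C(C)/C=C/C=C(C)/C=C/C1=C(C)[C@@H](O[Si](C)(C)C(C)(C)C)[C@@H](O[Si](C)(C)C(C)(C)C)CC1(C)C | intermediate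
33 | (3S,4R,3′R,6′R)-β,ε-carotene-3,4,3′-triol (all-E) | CC1=C[C@H](O)CC(C)(C)[C@H]1/C=C/C(C)=C/C=C/C(C)=C/C=C/C=C(C)/C=C/C=C(C)/C=C/C1=C(C)[C@@H](O)[C@@H](O)CC1(C)C | target

## Step count and risks

Total step count: 25.
Longest linear sequence: 16 steps (steps 1–5, 6–14, 24–25; the β arm, steps 1–5, 15–23, 24–25, is equally long).

Steps most likely to fail:

**Step 5 (lipase resolution; the selectivity factor on this hindered ring alcohol may be too low).** The fallback sets out from 5 and comes back at 8 and at 23, replacing steps 3–5 by a resolution through diastereomers. Mitsunobu esterification of 5 with (R)-O-methylmandelic acid (PPh3, DIAD, THF) inverts C4 and gives two trans esters, ethyl (1R,4R)-4-{[(2R)-2-methoxy-2-phenylacetyl]oxy}-2,6,6-trimethylcyclohex-2-ene-1-carboxylate F1 and ethyl (1S,4S)-4-{[(2R)-2-methoxy-2-phenylacetyl]oxy}-2,6,6-trimethylcyclohex-2-ene-1-carboxylate F2. They are separated by chromatography or crystallisation; K2CO3 in ethanol then turns F1 into 8 and F2 into 23.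

**Step 9 (the aldehyde 12 can epimerise at C1 or slip into conjugation under the basic olefination).** The fallback sets out from 11 and comes back at 14, so that C1 is never next to a carbonyl. Mitsunobu thioetherification of 11 with 1-phenyl-1H-tetrazole-5-thiol gives 5-({[(1R,4R)-4-TBSO-2,6,6-trimethylcyclohex-2-en-1-yl]methyl}sulfanyl)-1-phenyl-1H-tetrazole F3. Molybdate-catalysed H2O2 oxidation gives 5-({[(1R,4R)-4-TBSO-2,6,6-trimethylcyclohex-2-en-1-yl]methyl}sulfonyl)-1-phenyl-1H-tetrazole F4. Julia–Kocienski olefination of F4 (KHMDS, DME, −60 °C) with commercial ethyl (2E)-3-methyl-4-oxobut-2-enoate then gives 14.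

**Step 21 (the enal 28 is very hindered and carries a γ-H with a β-silyloxy group, so base may cause elimination to a safranal-type dienal before olefination).** The fallback sets out from 28 and comes back at 29 without any carbanion. Takai iodo-olefination (CrCl2, CHI3, THF, 0 °C) gives (3R,4S)-3,4-bis(TBSO)-1-[(E)-2-iodoethenyl]-2,6,6-trimethylcyclohex-1-ene F5. Suzuki–Miyaura coupling of F5 with commercial ethyl (2Z)-3-(4,4,5,5-tetramethyl-1,3,2-dioxaborolan-2-yl)but-2-enoate (Pd(PPh3)4, aq. K3PO4, THF) gives 29 with both alkene geometries retained.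

## Further compounds

F1 | step 5 | ethyl (1R,4R)-4-{[(2R)-2-methoxy-2-phenylacetyl]oxy}-2,6,6-trimethylcyclohex-2-ene-1-carboxylate | CC1=C[C@H](OC(=O)[C@H](OC)c2ccccc2)CC(C)(C)[C@H]1C(=O)OCC
F2 | step 5 | ethyl (1S,4S)-4-{[(2R)-2-methoxy-2-phenylacetyl]oxy}-2,6,6-trimethylcyclohex-2-ene-1-carboxylate | CC1=C[C@@H](OC(=O)[C@H](OC)c2ccccc2)CC(C)(C)[C@@H]1C(=O)OCC
F3 | step 9 | 5-({[(1R,4R)-4-TBSO-2,6,6-trimethylcyclohex-2-en-1-yl]methyl}sulfanyl)-1-phenyl-1H-tetrazole | CC1=C[C@H](O[Si](C)(C)C(C)(C)C)CC(C)(C)[C@H]1CSc1nnnn1-c1ccccc1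
F4 | step 9 | 5-({[(1R,4R)-4-TBSO-2,6,6-trimethylcyclohex-2-en-1-yl]methyl}sulfonyl)-1-phenyl-1H-tetrazole | CC1=C[C@H](O[Si](C)(C)C(C)(C)C)CC(C)(C)[C@H]1CS(=O)(=O)c1nnnn1-c1ccccc1
F5 | step 21 | (3R,4S)-3,4-bis(TBSO)-1-[(E)-2-iodoethenyl]-2,6,6-trimethylcyclohex-1-ene | I/C=C/C1=C(C)[C@@H](O[Si](C)(C)C(C)(C)C)[C@@H](O[Si](C)(C)C(C)(C)C)CC1(C)C
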